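**The ceiling.** I could not get more J plus L out of a flask than its D paid for, one X going into each: in elm they read 51.6% at 6.00 h, against a D charge worth 50.0% of the E and Q charged, a match within a scatter of 1 percentage point per reading. The new flask holds as much D as E and Q together, so to stop short for want of D, it had to lose its D before 10 h.

| setting | elm | maple | birch | flask |
|---|---|---|---|---|
| E | 0.020 M | 0.020 M | 0.010 M | 0.020 M |
| Q | 0.020 M | 0.020 M | 0.010 M | 0.020 M |
| D | 0.020 M | 0.080 M | 0.040 M | 0.0400 M |
| remark | run made earlier | run made earlier | run made earlier |  |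
| time |  |  |  | 10 h |

- elm (time / h: J / %, L / %, E / %): 0.500: 3.1, 2.6, 36.3; 0.667: 5.9, 3.6, 36.1; 1.00: 5.4, 6.0, 32.3; 1.50: 8.7, 7.9, 29.5; 2.50: 12.1, 12.8, 25.9; 4.00: 20.5, 20.1, 20.2; 6.00: 26.7, 24.9, 17.6
- maple (time / h: J / %, L / %, E / %): 0.500: 0.5, 3.5, 35.5; 0.667: 3.1, 4.2, 35.1; 1.00: 4.5, 6.7, 32.9; 1.50: 7.4, 7.9, 31.8; 2.50: 15.0, 12.5, 27.8; 4.00: 19.6, 20.1, 21.3; 6.00: 29.5, 28.2, 13.7
- birch (time / h: J / %, L / %, E / %): 0.500: 5.2, 3.3, 33.8; 1.50: 15.2, 11.7, 27.7; 3.00: 26.0, 22.4, 17.5; 4.00: 31.4, 29.3, 11.8; 6.00: 40.6, 41.1, 7.5

(standard deviation of a reading: 1 percentage point)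

- X is single-handed; E and Q are mirror images of each other, charged as a racemate, each of them at the stated concentration
- as a solid, counted per litre of solution: D
- on the list of suspects stand: X + E -> J; X + Q -> L; E <-> Z; Q <-> Z; J <-> L; D <-> X; 2 X -> G
- at the start none of D is in solution
- what has gone into Z counts as reacted
- an excess is below zero if the other one leads
- the handed part of X does not stay in what it makes, so the products of the two hands are mirror images too

- excess of J over L in the product at 30 min
- excess of J over L in the product at 10 h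
- part of the E and Q charged together that has reacted at 10 h

**First round.** Elm and maple read alike in J plus L at 4.00 h, despite different D, and elm's reading gives a pace of 0.00406 M h⁻¹. The D charge over that pace, τ = 9.85 h, is the spending time, and it lands just under 10 h.

**Second round.** Birch slowed, though: with 0.00786 M unconverted at 4.00 h, it then made 0.00210 M h⁻¹. I put that back in for the flask's last stretch, and τ became 11.7 h. So I expected D to outlast the run, with about 8.71% of it left.

**The forecast.** In the order asked, it gave 2%, 2% and 90%, holding that “the amount of D doesn't matter while solid remains”.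

**The result.** In the same order, the flask gave 10.2%, 0.213% and 89.8%.

    X + E → J (k = 11.0 M⁻¹ min⁻¹)
    X + Q → L (k = 5.10 M⁻¹ min⁻¹)
    E ⇌ Z (K = 0.640, k = 0.0240 min⁻¹)
    Q ⇌ Z (K = 0.640, k = 0.0240 min⁻¹)
    J ⇌ L (k = 0.0610 min⁻¹)
    D ⇌ X, rate k6*(cs6 - [X]) while solid is left; crystals form when [X] > cs6 (solubility = 1.70 mM, k = 0.0530 min⁻¹)
    2 X → G (k = 1.70 M⁻¹ min⁻¹)

**The spending.** Through its 10 h, D dissolved while E and Q exchanged through Z, and against my τ of 11.7 h, 9.46% of the D charge still stood at the end, with J and L at 43.2% each. J and L interconverted with a relaxation half-life, by that step alone, of 0.0947 h, short against the run. The neighbour flask with 0.024 M of D has τ = 5.91 h, and there D, the limiting reagent, stood at 0% at 10.0 h, with J and L at 29.7% each.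

Readings and results are calculated on assumed constants, noise included.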